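**Retrosynthetic overview**

1. Last event: the O1–C2 bond of the dihydropyran ring (with C4–C4a made in the same flask) is formed on the 1,1-dimethylallyl aryl ether of the otherwise complete, unprotected chalcone, by a thermal [3,3] shift of the C5 unit from oxygen to the ortho carbon and then acid-catalysed 6-endo closure of the freed phenol onto the dimethyl-substituted carbon.
2. Enone C=C: Claisen–Schmidt condensation of the ring A methyl ketone with the ring B aldehyde; the tertiary allyl ether is the only mask on the ring B oxygen and later becomes part of the target.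
3. Ring A ketone: the dihydrofuran ring comes from 5-exo opening of an (S)-epoxide by the 4-phenoxide (inversion to R); the epoxide comes from catalyst-controlled epoxidation of a 5-prenyl ketone made by iodination and Stille prenylation of 2,4-dihydroxyacetophenone.
4. Enabling feature: O1 and C4 of the dihydropyran ring sit on neighbouring aromatic carbons (C8a, C4a), C2 is a gem-dimethyl carbon, and C6 (para to O1) carries the enone; the C2–C3–C4 unit can therefore ride on O1 as an allyl ether, move to either of two equivalent ortho carbons, and close back on O1 through a tertiary cation at C2.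
5. Ring order: dihydrofuran ring (step 7), enone (step 8), dihydropyran ring last (step 9).

Key step: step 9

Remark: the enantiomer of the Shi ketone is taken as accessible from L-fructose by the two steps used in the D series; the target stereocentre is (R) as read from the SMILES.

**Step 1**
Reactants: 1 4-hydroxybenzaldehyde; 2 3-chloro-3-methylbut-1-yne
Product: 3 4-[(2-methylbut-3-yn-2-yl)oxy]benzaldehyde
Conditions: K2CO3, KI (cat.), CuI (cat.), DMF, 60 °C
Reagents that add atoms: 3-chloro-3-methylbut-1-yne (compound 2), CC(C)(Cl)C#C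
Why: Copper-assisted Williamson-type O-alkylation of the phenoxide by the tertiary propargylic chloride is the standard entry to aryl 1,1-dimethylpropargyl ethers and should work well with the acidic para-formyl phenol.

**Step 2**
Reactants: 3 4-[(2-methylbut-3-yn-2-yl)oxy]benzaldehyde
Product: 4 4-[(2-methylbut-3-en-2-yl)oxy]benzaldehyde
Conditions: H2 (1 atm), Pd/CaCO3 poisoned with Pb(OAc)2, quinoline, EtOAc, 23 °C; evaporation below 30 °C
Reagents that add atoms: none
Why: Lindlar-type semi-hydrogenation should stop at the terminal alkene and leave the aldehyde and the tertiary C–O bond intact, and keeping the ether cool avoids a premature Claisen rearrangement.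

**Step 3**
Reactants: 5 1-(2,4-dihydroxyphenyl)ethan-1-one
Product: 6 1-(2,4-dihydroxy-5-iodophenyl)ethan-1-one
Conditions: BnMe3N·ICl2 (1.05 equiv), NaHCO3, CH2Cl2/MeOH, 23 °C
Reagents that add atoms: benzyltrimethylammonium dichloroiodate, C[N+](C)(C)Cc1ccccc1.Cl[I-]Cl
Why: Electrophilic aromatic iodination should go to C5, which is ortho to the free 4-hydroxyl, para to the chelated 2-hydroxyl and less hindered than C3 between the two oxygens, and one equivalent of the mild iodine donor limits di-iodination.

**Step 4**
Reactants: 6 1-(2,4-dihydroxy-5-iodophenyl)ethan-1-one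
Product: 7 1-(4-{[tert-butyl(dimethyl)silyl]oxy}-2-hydroxy-5-iodophenyl)ethan-1-one
Conditions: TBSCl (1.1 equiv), imidazole, DMF, 0 °C
Reagents that add atoms: tert-butyldimethylsilyl chloride, CC(C)(C)[Si](C)(C)Cl
Why: Silylation should occur only at the free 4-hydroxyl because the 2-hydroxyl is hydrogen-bonded to the acetyl group, and the silyl ether blocks phenol oxidation and premature cyclisation in the next two steps.

**Step 5**
Reactants: 7 1-(4-{[tert-butyl(dimethyl)silyl]oxy}-2-hydroxy-5-iodophenyl)ethan-1-one; 8 tributyl(3-methylbut-2-en-1-yl)stannane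
Product: 9 1-[4-{[tert-butyl(dimethyl)silyl]oxy}-2-hydroxy-5-(3-methylbut-2-en-1-yl)phenyl]ethan-1-one
Conditions: Pd(PPh3)4 (5 mol %), DMF (degassed), 90 °C
Reagents that add atoms: tributyl(3-methylbut-2-en-1-yl)stannane (compound 8), CC(C)=CC[Sn](CCCC)(CCCC)CCCC
Why: In this Migita–Kosugi–Stille coupling, oxidative addition into the C–I bond, allyl transfer from tin and reductive elimination at the less substituted allyl terminus should give the linear prenyl arene under neutral conditions that spare the silyl ether and the ketone.

**Step 6**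
Reactants: 9 1-[4-{[tert-butyl(dimethyl)silyl]oxy}-2-hydroxy-5-(3-methylbut-2-en-1-yl)phenyl]ethan-1-one
Product: 10 1-[4-{[tert-butyl(dimethyl)silyl]oxy}-5-{[(2S)-3,3-dimethyloxiran-2-yl]methyl}-2-hydroxyphenyl]ethan-1-one
Conditions: 1,2:4,5-di-O-isopropylidene-β-L-erythro-2,3-hexodiulo-2,6-pyranose (enantiomer of the Shi ketone, 30 mol %), Oxone (2KHSO5·KHSO4·K2SO4), K2CO3, Bu4NHSO4, MeCN/CH2(OMe)2, aq. Na2B4O7/Na2EDTA buffer (pH 10.5), 0 °C
Reagents that add atoms: potassium peroxymonosulfate (active component of Oxone), [K+].[O-]S(=O)(=O)OO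
Why: In this Shi-type asymmetric epoxidation the chiral dioxirane reacts through a spiro transition state; the D-fructose ketone gives the (R)-epoxide from R–CH2–CH=CMe2 olefins, so its enantiomer should give the (S)-epoxide under catalyst control, and the electron-rich trisubstituted alkene should react much faster than the acyl-deactivated arene.

**Step 7**
Reactants: 10 1-[4-{[tert-butyl(dimethyl)silyl]oxy}-5-{[(2S)-3,3-dimethyloxiran-2-yl]methyl}-2-hydroxyphenyl]ethan-1-one
Product: 12 1-[(2R)-6-hydroxy-2-(2-hydroxypropan-2-yl)-2,3-dihydro-1-benzofuran-5-yl]ethan-1-one, via free phenol epoxide 11 (not isolated)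
Conditions: K2CO3, MeOH, 23 °C
Reagents that add atoms: none
Why: Base-catalysed methanolysis of the aryl silyl ether frees the 4-phenoxide 11, which should open the epoxide at the secondary carbon in a 5-exo-tet SN2 reaction with inversion (S to R), the known base-mediated route from o-(epoxyprenyl)phenols to 2-(2-hydroxypropan-2-yl)dihydrobenzofurans, while attack at the tertiary carbon is disfavoured without acid.

**Step 8**
Reactants: 12 1-[(2R)-6-hydroxy-2-(2-hydroxypropan-2-yl)-2,3-dihydro-1-benzofuran-5-yl]ethan-1-one; 4 4-[(2-methylbut-3-en-2-yl)oxy]benzaldehyde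
Product: 14 (2E)-1-[(2R)-6-hydroxy-2-(2-hydroxypropan-2-yl)-2,3-dihydro-1-benzofuran-5-yl]-3-{4-[(2-methylbut-3-en-2-yl)oxy]phenyl}prop-2-en-1-one, via aldol adduct 13 (not isolated)
Conditions: KOH (50% aq., 10 equiv), EtOH, 0 to 23 °C; then AcOH to pH 6
Reagents that add atoms: none
Why: In this Claisen–Schmidt condensation the methyl ketone enolate adds to the non-enolisable aldehyde and E1cB dehydration of aldol 13 should give the thermodynamically favoured E-enone; the tertiary allyl ether keeps the ring B oxygen from forming a deactivating phenoxide, and the ring A stereocentre carries no acidic hydrogen and is untouched.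

**Step 9**
Reactants: 14 (2E)-1-[(2R)-6-hydroxy-2-(2-hydroxypropan-2-yl)-2,3-dihydro-1-benzofuran-5-yl]-3-{4-[(2-methylbut-3-en-2-yl)oxy]phenyl}prop-2-en-1-one
Product: 17 (2E)-3-(2,2-dimethyl-3,4-dihydro-2H-1-benzopyran-6-yl)-1-[(2R)-6-hydroxy-2-(2-hydroxypropan-2-yl)-2,3-dihydro-1-benzofuran-5-yl]prop-2-en-1-one, via Claisen dienone 15 (not isolated), via o-prenylphenol chalcone 16 (not isolated)
Conditions: o-xylene, 130 °C, Ar; then 23 °C, CH2Cl2 co-solvent, TsOH·H2O (10 mol %)
Reagents that add atoms: none
Why: Heating should trigger the aromatic Claisen rearrangement, a concerted [3,3]-sigmatropic shift through a chair transition state in which the O–C(Me)2 bond of the ether breaks while the vinyl terminus bonds to the ortho carbon, and tautomerisation of dienone 15 gives the o-prenylphenol 16. The acid then protonates the trisubstituted alkene at C3 (Markovnikov), and the tertiary cation at the gem-dimethyl carbon is captured by the neighbouring phenol oxygen, which closes the dihydropyran ring through the O1–C2 bond. The closest known reaction types are the Claisen rearrangement of aryl 1,1-dimethylallyl ethers to o-prenylphenols and the acid-catalysed cycloisomerisation of o-prenylphenols to 2,2-dimethylchromans. The ring closes in the 6-endo-trig mode, which should win over 5-exo because only attack at the dimethyl-substituted carbon passes through a tertiary cation; no stereocentre is formed and the (R) centre of ring A is not involved. The C–C bond needs no regiocontrol because the para position carries the enone and the two ortho carbons are equivalent. Chemoselectivity rests on the deactivated tertiary alcohol (its cation would lie β to an aryloxy oxygen that is a poor neighbouring group because it is para to the ketone) and on the chelated 2'-hydroxyl, which should make flavanone formation slow under catalytic acid at ambient temperature.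

**Compound list**

1 | 4-hydroxybenzaldehyde | O=Cc1ccc(O)cc1 | starting material
2 | 3-chloro-3-methylbut-1-yne | CC(C)(Cl)C#C | starting material
3 | 4-[(2-methylbut-3-yn-2-yl)oxy]benzaldehyde | CC(C)(Oc1ccc(C=O)cc1)C#C | intermediate
4 | 4-[(2-methylbut-3-en-2-yl)oxy]benzaldehyde | CC(C)(Oc1ccc(C=O)cc1)C=C | intermediate
5 | 1-(2,4-dihydroxyphenyl)ethan-1-one | CC(=O)c1ccc(O)cc1O | starting material
6 | 1-(2,4-dihydroxy-5-iodophenyl)ethan-1-one | CC(=O)c1cc(I)c(O)cc1O | intermediate
7 | 1-(4-{[tert-butyl(dimethyl)silyl]oxy}-2-hydroxy-5-iodophenyl)ethan-1-one | CC(=O)c1cc(I)c(O[Si](C)(C)C(C)(C)C)cc1O | intermediate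
8 | tributyl(3-methylbut-2-en-1-yl)stannane | CC(C)=CC[Sn](CCCC)(CCCC)CCCC | starting material
9 | 1-[4-{[tert-butyl(dimethyl)silyl]oxy}-2-hydroxy-5-(3-methylbut-2-en-1-yl)phenyl]ethan-1-one | CC(=O)c1cc(CC=C(C)C)c(O[Si](C)(C)C(C)(C)C)cc1O | intermediate
10 | 1-[4-{[tert-butyl(dimethyl)silyl]oxy}-5-{[(2S)-3,3-dimethyloxiran-2-yl]methyl}-2-hydroxyphenyl]ethan-1-one | CC(=O)c1cc(C[C@@H]2OC2(C)C)c(O[Si](C)(C)C(C)(C)C)cc1O | intermediate
11 | 1-[5-{[(2S)-3,3-dimethyloxiran-2-yl]methyl}-2,4-dihydroxyphenyl]ethan-1-one (present as its phenoxide) | CC(=O)c1cc(C[C@@H]2OC2(C)C)c(O)cc1O | intermediate (not isolated)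
12 | 1-[(2R)-6-hydroxy-2-(2-hydroxypropan-2-yl)-2,3-dihydro-1-benzofuran-5-yl]ethan-1-one | CC(=O)c1cc2c(cc1O)O[C@@H](C(C)(C)O)C2 | intermediate
13 | 3-hydroxy-1-[(2R)-6-hydroxy-2-(2-hydroxypropan-2-yl)-2,3-dihydro-1-benzofuran-5-yl]-3-{4-[(2-methylbut-3-en-2-yl)oxy]phenyl}propan-1-one (both epimers at C3) | C=CC(C)(C)Oc1ccc(C(O)CC(=O)c2cc3c(cc2O)O[C@@H](C(C)(C)O)C3)cc1 | intermediate (not isolated)
14 | (2E)-1-[(2R)-6-hydroxy-2-(2-hydroxypropan-2-yl)-2,3-dihydro-1-benzofuran-5-yl]-3-{4-[(2-methylbut-3-en-2-yl)oxy]phenyl}prop-2-en-1-one | C=CC(C)(C)Oc1ccc(/C=C/C(=O)c2cc3c(cc2O)O[C@@H](C(C)(C)O)C3)cc1 | intermediate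
15 | (2E)-1-[(2R)-6-hydroxy-2-(2-hydroxypropan-2-yl)-2,3-dihydro-1-benzofuran-5-yl]-3-[3-(3-methylbut-2-en-1-yl)-4-oxocyclohexa-1,5-dien-1-yl]prop-2-en-1-one (both epimers at the ring sp3 carbon) | CC(C)=CCC1C=C(/C=C/C(=O)c2cc3c(cc2O)O[C@@H](C(C)(C)O)C3)C=CC1=O | intermediate (not isolated)
16 | (2E)-3-[4-hydroxy-3-(3-methylbut-2-en-1-yl)phenyl]-1-[(2R)-6-hydroxy-2-(2-hydroxypropan-2-yl)-2,3-dihydro-1-benzofuran-5-yl]prop-2-en-1-one | CC(C)=CCc1cc(/C=C/C(=O)c2cc3c(cc2O)O[C@@H](C(C)(C)O)C3)ccc1O | intermediate (not isolated)
17 | (2E)-3-(2,2-dimethyl-3,4-dihydro-2H-1-benzopyran-6-yl)-1-[(2R)-6-hydroxy-2-(2-hydroxypropan-2-yl)-2,3-dihydro-1-benzofuran-5-yl]prop-2-en-1-one | CC1(C)CCc2cc(/C=C/C(=O)c3cc4c(cc3O)O[C@@H](C(C)(C)O)C4)ccc2O1 | target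

**Step count and risks**

Total step count: 9 (steps 1–2 ring B branch, steps 3–7 ring A branch, steps 8–9 after union). Longest linear sequence: 7 steps (compound 5 to compound 17, steps 3–9).

Step 9 is the most exposed. In the acid stage, ionisation and dehydration of the ring A tertiary carbinol, or acid-promoted oxa-Michael closure of the 2'-hydroxychalcone to a flavanone, may compete with protonation of the prenyl alkene. In the thermal stage the tertiary allyl ether may lose isoprene instead of rearranging. The fallback closes the dihydropyran ring before the union, on a substrate with no acid-sensitive group. It sets out from compound 4: heating in o-xylene at 130 °C should give 4-hydroxy-3-(3-methylbut-2-en-1-yl)benzaldehyde F1. TsOH·H2O in toluene at 80 °C should then close it to 2,2-dimethyl-3,4-dihydro-2H-1-benzopyran-6-carbaldehyde F2 by the same tertiary-cation O–C closure. Claisen–Schmidt condensation of this aldehyde with compound 12 (KOH, EtOH, 23 °C) comes back to the route at compound 17.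

Step 6 is next. Facial selectivity may be incomplete, the aryl silyl ether may hydrolyse early at pH 10.5, and the o-hydroxyaryl ketone may suffer peroxide-mediated (Dakin-type) degradation. The fallback builds the heterocycle and the stereocentre by palladium catalysis and sets out from compound 6. Asymmetric heteroannulation of the free iodophenol with isoprene (Pd2(dba)3, chiral phosphine ligand, Na2CO3; Heck insertion, then allylic C–O closure under ligand control) should give 1-[(2R)-6-hydroxy-2-(prop-1-en-2-yl)-2,3-dihydro-1-benzofuran-5-yl]ethan-1-one F3. Mukaiyama hydration of its isopropenyl group (Co(acac)2, PhSiH3, O2, i-PrOH, 23 °C) comes back to the route at compound 12 and bypasses steps 4 to 7.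

Step 5 is third. Allylic transposition during transmetalation or reductive elimination may deliver the branched 1,1-dimethylallyl arene, and protodestannylation may consume the stannane. The fallback replaces the cross-coupling by electrophilic aromatic substitution and sets out from compound 5. Friedel–Crafts prenylation with 2-methylbut-3-en-2-ol and BF3·OEt2 in dioxane at 23 °C should give 1-[2,4-dihydroxy-5-(3-methylbut-2-en-1-yl)phenyl]ethan-1-one F4, to be separated from the 3-prenyl isomer. Selective silylation of its 4-hydroxyl (TBSCl, imidazole, DMF, 0 °C) comes back to the route at compound 9.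

**Further compounds**

F1 | step 9 | 4-hydroxy-3-(3-methylbut-2-en-1-yl)benzaldehyde | CC(C)=CCc1cc(C=O)ccc1O
F2 | step 9 | 2,2-dimethyl-3,4-dihydro-2H-1-benzopyran-6-carbaldehyde | CC1(C)CCc2cc(C=O)ccc2O1
F3 | step 6 | 1-[(2R)-6-hydroxy-2-(prop-1-en-2-yl)-2,3-dihydro-1-benzofuran-5-yl]ethan-1-one | CC(=O)c1cc2c(cc1O)O[C@@H](C(C)=C)C2
F4 | step 5 | 1-[2,4-dihydroxy-5-(3-methylbut-2-en-1-yl)phenyl]ethan-1-one | CC(=O)c1cc(CC=C(C)C)c(O)cc1O
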